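Everything rests on opening the oxygen ring of the chroman at C4a–C4 and O1–C2: C2 with its two methyls, C3 and C4 then arrive as one five-carbon allylic cation, while O1 is simply the ring A hydroxyl on C8a. The key step exploits the fact that this hydroxyl, para to the acyl-bearing C6, sits next to a free, strongly nucleophilic ring carbon (C4a): Friedel–Crafts C-alkylation and capture of the resulting tertiary cation by that oxygen forge both bonds and the ring in one flask. The precursor is a symmetric 2,4,6-trihydroxyphenyl ketone whose ring B carries bromine ortho to its phenol, a placeholder for the acid-sensitive second prenyl group, installed afterwards under base.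

Key step: step 3

Remark: the target has no stereocentre and no configured double bond, so no stereocontrol is needed. Chroman numbering (O1, C2, C3, C4, C4a, C5 to C8, C8a) is used for the bicyclic part; ring A is its benzene ring and ring B is the 4-hydroxyphenyl ring.
Remark: bromine rather than iodine is kept as the placeholder because it tolerates both BF3 steps. The phenols stay free in the coupling because acetates or silyl ethers would not survive hot aqueous phosphate anyway.

Step 1
Reactants: 1 3-(4-hydroxyphenyl)propanoic acid
Product: 2 3-(3-bromo-4-hydroxyphenyl)propanoic acid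
Conditions: NBS (1.0 equiv, in portions), MeCN, 0 °C to rt, dark
Reagents that add atoms: N-bromosuccinimide, O=C1CCC(=O)N1Br
Why: Electrophilic aromatic bromination, in which the hydroxyl directs to its two equivalent ortho positions (para is blocked by the side chain) and the first bromine lowers the reactivity of the ring enough for one equivalent of NBS to stop at the monobromide.

Step 2
Reactants: 2 3-(3-bromo-4-hydroxyphenyl)propanoic acid; 3 phloroglucinol (1.2 equiv)
Product: 4 3-(3-bromo-4-hydroxyphenyl)-1-(2,4,6-trihydroxyphenyl)propan-1-one
Conditions: BF3·OEt2 (neat, as solvent), 85 °C, 2 h; then 10% aq NaOAc, rt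
Reagents that add atoms: none
Why: Friedel–Crafts acylation with the free acid activated by BF3, in which all three ring carbons of phloroglucinol are equivalent, its ring is far more nucleophilic than the bromophenol ring of the acid, and the conjugated, chelated ketone that results is deactivated toward a second acylation.

Step 3
Reactants: 4 3-(3-bromo-4-hydroxyphenyl)-1-(2,4,6-trihydroxyphenyl)propan-1-one; 5 2-methylbut-3-en-2-ol (1.0 equiv)
Product: 7 3-(3-bromo-4-hydroxyphenyl)-1-(5,7-dihydroxy-2,2-dimethylchroman-6-yl)propan-1-one, via C-prenyl ketone 6 (not isolated)
Conditions: BF3·OEt2 (0.3 equiv), dry 1,4-dioxane, 5 added over 2 h at rt; then 50 °C until 6 is consumed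
Reagents that add atoms: none
Why: BF3 ionises the tertiary allylic alcohol 5 to the 1,1-dimethylallyl cation, whose unsubstituted terminus is attacked by one of the two equivalent free carbons of ring A (Friedel–Crafts alkylation, giving 6 and the C4a–C4 bond), after which protonation of the trisubstituted alkene places a tertiary cation at C2 that the flanking phenol oxygen captures (O1–C2 bond). The closest known reaction type is the acid-catalysed chroman annulation of acylphloroglucinols with 2-methylbut-3-en-2-ol or isoprene. The one ring formed, the six-membered oxygen ring, closes by Markovnikov addition of the hydroxyl to the prenyl alkene, formally a 6-endo-trig closure, preferred over the 5-exo alternative because it runs through the tertiary and not the secondary cation. No stereocentre arises, since C2 carries two identical methyl groups. Chemoselectivity for ring A should follow from its three oxygen donors against the single donor and the bromine of ring B, and mono-annulation from adding only one equivalent of 5 slowly. The step also needs closure through the oxygen para to the acyl group, which is expected to be favoured because that hydroxyl is never held in the hydrogen-bonded chelate with the carbonyl whereas the competing ortho hydroxyl is held there part of the time (only one ortho hydroxyl can chelate at once, so the preference is not absolute), and the ortho-closed 8-acyl isomer is therefore the by-product to expect and to remove by chromatography.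

Step 4
Reactants: 7 3-(3-bromo-4-hydroxyphenyl)-1-(5,7-dihydroxy-2,2-dimethylchroman-6-yl)propan-1-one; 8 prenylboronic acid pinacol ester (2.0 equiv)
Product: 9 1-(5,7-dihydroxy-2,2-dimethylchroman-6-yl)-3-[4-hydroxy-3-(3-methylbut-2-en-1-yl)phenyl]propan-1-one (target)
Conditions: Pd(OAc)2 (5 mol %), tBuXPhos (2-di-tert-butylphosphino-2′,4′,6′-triisopropylbiphenyl, 10 mol %), K3PO4 (6 equiv, aq), MeCN, 70 °C, Ar; work-up at 0 °C with pH 6 phosphate buffer
Reagents that add atoms: none
Why: Suzuki–Miyaura coupling of an aryl bromide with an allylboronate, in which the bulky di-tert-butylbiarylphosphine should drive the allyl ligand to its less hindered primary σ-bound form before reductive elimination, so that the linear 3-methylbut-2-enyl group and not the 1,1-dimethylallyl isomer ends up on ring B, while the phenols ride through as phenoxides and the new ortho-prenylphenol never meets acid.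

Compound list
1 | 3-(4-hydroxyphenyl)propanoic acid | O=C(O)CCc1ccc(O)cc1 | starting material
2 | 3-(3-bromo-4-hydroxyphenyl)propanoic acid | O=C(O)CCc1ccc(O)c(Br)c1 | intermediate
3 | phloroglucinol (benzene-1,3,5-triol) | Oc1cc(O)cc(O)c1 | starting material
4 | 3-(3-bromo-4-hydroxyphenyl)-1-(2,4,6-trihydroxyphenyl)propan-1-one | O=C(CCc1ccc(O)c(Br)c1)c1c(O)cc(O)cc1O | intermediate
5 | 2-methylbut-3-en-2-ol | CC(C)(O)C=C | starting material
6 | C-prenyl ketone, 3-(3-bromo-4-hydroxyphenyl)-1-[2,4,6-trihydroxy-3-(3-methylbut-2-en-1-yl)phenyl]propan-1-one (formed and consumed in the flask in step 3) | O=C(CCc1ccc(O)c(Br)c1)c1c(O)cc(O)c(CC=C(C)C)c1O | intermediate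
7 | 3-(3-bromo-4-hydroxyphenyl)-1-(5,7-dihydroxy-2,2-dimethylchroman-6-yl)propan-1-one | O=C(CCc1ccc(O)c(Br)c1)c1c(O)cc2c(c1O)CCC(C)(C)O2 | intermediate
8 | prenylboronic acid pinacol ester, 4,4,5,5-tetramethyl-2-(3-methylbut-2-en-1-yl)-1,3,2-dioxaborolane | CC(C)=CCB1OC(C)(C)C(C)(C)O1 | starting material
9 | 1-(5,7-dihydroxy-2,2-dimethylchroman-6-yl)-3-[4-hydroxy-3-(3-methylbut-2-en-1-yl)phenyl]propan-1-one | CC(C)=CCc1cc(CCC(=O)c2c(O)cc3c(c2O)CCC(C)(C)O3)ccc1O | target

Total step count: 4. Longest linear sequence: 4 steps (1 to 2 to 4 to 7 to 9).

Steps most likely to fail

Step 3. The ring may close through the hydroxyl ortho to the acyl group instead of the para one, and a second alkylation with annulation may occur at the remaining free ring A carbon. The fallback fixes the ring oxygen before the carbon–carbon bond is made and sets out from 4. With one equivalent of base, the para hydroxyl of ring A (the most acidic one, and the only one on that ring not chelated to the ketone) should be etherified first. 3-Chloro-3-methylbut-1-yne with DBU and catalytic CuCl2 in MeCN at 0 °C should give the aryl propargyl ether 3-(3-bromo-4-hydroxyphenyl)-1-[2,6-dihydroxy-4-(2-methylbut-3-yn-2-yloxy)phenyl]propan-1-one F1. Heating F1 in xylene at 140 °C should bring about the aromatic Claisen rearrangement, hydrogen shift and oxa-6π electrocyclisation onto either of the two equivalent neighbouring ring carbons. This should give 3-(3-bromo-4-hydroxyphenyl)-1-(5,7-dihydroxy-2,2-dimethyl-2H-chromen-6-yl)propan-1-one F2. Hydrogenation of the C3=C4 alkene of F2 with H2 and RhCl(PPh3)3 in benzene–ethanol at rt, which leaves the aryl bromide and the ketone alone, comes back to the route at 7.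

Step 4. The allyl group may be transferred through its tertiary end, the bromine may be lost reductively, or oxidative addition may stall on the phenoxide-bearing ring. The fallback replaces prenyl transfer by allyl transfer followed by olefin metathesis and sets out from 7. Stille coupling with allyltributylstannane (Pd(PPh3)4, DMF, 90 °C, no base, phenols neutral) should give 1-(5,7-dihydroxy-2,2-dimethylchroman-6-yl)-3-[4-hydroxy-3-(prop-2-en-1-yl)phenyl]propan-1-one F3. An allyl group has identical termini, so no regiochemical question arises. Cross-metathesis of F3 with excess 2-methylbut-2-ene (second-generation Grubbs catalyst, CH2Cl2, 40 °C) should then convert the terminal alkene into the trisubstituted prenyl alkene and come back to the route at 9.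

Step 2. In hot BF3·OEt2 the free phenol of the acid may be acylated in competition (ester oligomers), C-acylation may stay incomplete, and isolation from the boron-containing mixture may be poor. The fallback is a Houben–Hoesch ketone synthesis and sets out from 3. Purchased 3-(4-hydroxyphenyl)propanenitrile F4 would be brominated as in step 1 (NBS, MeCN, 0 °C) to 3-(3-bromo-4-hydroxyphenyl)propanenitrile F5. Condensation of F5 with 3 (ZnCl2, dry HCl gas, Et2O, 0 °C) should precipitate 3-(3-bromo-4-hydroxyphenyl)-1-(2,4,6-trihydroxyphenyl)propan-1-iminium chloride F6. Hydrolysis of F6 in water at 100 °C comes back to the route at 4.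

Further compounds
F1 | step 3 | 3-(3-bromo-4-hydroxyphenyl)-1-[2,6-dihydroxy-4-(2-methylbut-3-yn-2-yloxy)phenyl]propan-1-one | O=C(CCc1ccc(O)c(Br)c1)c1c(O)cc(OC(C)(C)C#C)cc1O
F2 | step 3 | 3-(3-bromo-4-hydroxyphenyl)-1-(5,7-dihydroxy-2,2-dimethyl-2H-chromen-6-yl)propan-1-one | O=C(CCc1ccc(O)c(Br)c1)c1c(O)cc2c(c1O)C=CC(C)(C)O2
F3 | step 4 | 1-(5,7-dihydroxy-2,2-dimethylchroman-6-yl)-3-[4-hydroxy-3-(prop-2-en-1-yl)phenyl]propan-1-one | C=CCc1cc(CCC(=O)c2c(O)cc3c(c2O)CCC(C)(C)O3)ccc1O
F4 | step 2 | 3-(4-hydroxyphenyl)propanenitrile | N#CCCc1ccc(O)cc1
F5 | step 2 | 3-(3-bromo-4-hydroxyphenyl)propanenitrile | N#CCCc1ccc(O)c(Br)c1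
F6 | step 2 | 3-(3-bromo-4-hydroxyphenyl)-1-(2,4,6-trihydroxyphenyl)propan-1-iminium chloride | [NH2+]=C(CCc1ccc(O)c(Br)c1)c1c(O)cc(O)cc1O.[Cl-]
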